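**Retrosynthetic overview**
1. Target ⇐ its bis-MOM ether ⇐ Cβ–aryl bond, made by coupling a palladium ketone homoenolate (from ring-opening of a ring A 1-arylcyclopropanol) with 6-bromo-2,2-dimethylchromane (ring B); both carbons joined are normally electrophilic.
2. 1-Arylcyclopropanol ⇐ ring A aryllithium (ortho-metalation between two OMOM groups) + cyclopropanone (from its ethyl hemiacetal).
3. Ring A chroman ⇐ phloroglucinol + 2-methylbut-3-en-2-ol; ring B chroman ⇐ 4-bromophenol + isoprene.
4. Ring order: the two pyran rings are made first, separately; then the sacrificial cyclopropane, which is opened in the key coupling to reveal the ketone.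

Assumption: the SMILES has no stereocentre and no stereogenic double bond, so the target is achiral and no enantiocontrol is needed.

**Route**

Step 1
Reactants: 1 phloroglucinol (benzene-1,3,5-triol); 2 2-methylbut-3-en-2-ol
Product: 4 2,2-dimethylchromane-5,7-diol, via prenyltriol 3 (not isolated)
Conditions: 1 (3 equiv), 2 (1 equiv), BF3·OEt2, dioxane, rt then 50 °C
Reagents that add atoms: none
Why: Friedel–Crafts C-prenylation of the electron-rich triol by the BF3-ionised tertiary allylic alcohol, then acid-catalysed Markovnikov hydroalkoxylation of the prenyl alkene by a neighbouring OH, closes the chroman; the symmetry of 1 allows only one chroman isomer and excess 1 suppresses a second annulation.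

Step 2
Reactants: 4 2,2-dimethylchromane-5,7-diol
Product: 5 5,7-bis(methoxymethoxy)-2,2-dimethylchromane
Conditions: NaH (2.4 equiv), MOMCl (2.4 equiv), DMF, 0 °C → rt
Reagents that add atoms: chloromethyl methyl ether (MOMCl), COCCl
Why: Williamson-type O-alkylation of both sodium phenoxides gives the bis-MOM ether, which directs the next metalation and is removed by mild acid at the end.

Step 3
Reactants: 5 5,7-bis(methoxymethoxy)-2,2-dimethylchromane; 6 1-ethoxycyclopropan-1-ol (cyclopropanone ethyl hemiacetal)
Product: 9 1-[5,7-bis(methoxymethoxy)-2,2-dimethylchroman-6-yl]cyclopropan-1-ol, via aryllithium 7 (not isolated), via cyclopropanone 8 (not isolated)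
Conditions: 5, n-BuLi (1.1 equiv), THF, 0 °C → rt, 1 h; separately 6 (1.3 equiv), MeMgBr (1.3 equiv), THF, −78 → 0 °C; combine at −78 °C → rt; aq NH4Cl
Reagents that add atoms: none
Why: Directed ortho-metalation removes the C6–H flanked by two chelating OMOM groups (C8–H has only one), and the aryllithium adds to the non-enolisable, strain-activated cyclopropanone released from the magnesium salt of 6, giving the tertiary cyclopropanol.

Step 4
Reactants: 10 4-bromophenol; 11 isoprene (2-methylbuta-1,3-diene)
Product: 13 6-bromo-2,2-dimethylchromane, via prenylphenol 12 (not isolated)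
Conditions: 11 (1.5 equiv), AgOSO2CF3 (5 mol %), ClCH2CH2Cl, rt
Reagents that add atoms: none
Why: Silver triflate-catalysed Friedel–Crafts ortho-prenylation of the phenol by isoprene, then Markovnikov hydroalkoxylation, closes the 2,2-dimethylchroman; the para bromine ends up at C6.

Step 5
Reactants: 9 1-[5,7-bis(methoxymethoxy)-2,2-dimethylchroman-6-yl]cyclopropan-1-ol; 13 6-bromo-2,2-dimethylchromane
Product: 15 1-(5,7-dihydroxy-2,2-dimethylchroman-6-yl)-3-(2,2-dimethylchroman-6-yl)propan-1-one, via bis-MOM ketone 14 (not isolated)
Conditions: 9 (1.0 equiv), 13 (1.2 equiv), Pd(OAc)2 (5 mol %), XPhos (10 mol %), Cs2CO3 (2 equiv), PhMe, 80 °C; filter through Celite; then HCl, MeOH, 50 °C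
Reagents that add atoms: none
Why: Palladium-catalysed ring-opening cross-coupling of a cyclopropanol (ketone homoenolate arylation): 13 adds oxidatively to zerovalent palladium, the cyclopropanol forms a palladium alkoxide, strain-driven β-carbon elimination gives the β-palladated ketone, and C(sp3)–C(sp2) reductive elimination (favoured over β-hydride elimination by the bulky biarylphosphine) forms the Cβ–aryl bond, after which methanolic HCl removes both MOM acetals by acetal exchange without opening the chroman ethers.

**Compound list**
1 | phloroglucinol (benzene-1,3,5-triol) | Oc1cc(O)cc(O)c1 | starting material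
2 | 2-methylbut-3-en-2-ol | CC(C)(O)C=C | starting material
3 | 2-(3-methylbut-2-en-1-yl)benzene-1,3,5-triol | CC(C)=CCc1c(O)cc(O)cc1O | intermediate
4 | 2,2-dimethylchromane-5,7-diol | CC1(C)CCc2c(O)cc(O)cc2O1 | intermediate
5 | 5,7-bis(methoxymethoxy)-2,2-dimethylchromane | CC1(C)CCc2c(OCOC)cc(OCOC)cc2O1 | intermediate
6 | 1-ethoxycyclopropan-1-ol | CCOC1(O)CC1 | starting material
7 | [5,7-bis(methoxymethoxy)-2,2-dimethylchroman-6-yl]lithium | [Li]c1c(OCOC)cc2OC(C)(C)CCc2c1OCOC | intermediate
8 | cyclopropanone | O=C1CC1 | intermediate
9 | 1-[5,7-bis(methoxymethoxy)-2,2-dimethylchroman-6-yl]cyclopropan-1-ol | CC1(C)CCc2c(OCOC)c(C3(O)CC3)c(OCOC)cc2O1 | intermediate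
10 | 4-bromophenol | Oc1ccc(Br)cc1 | starting material
11 | isoprene (2-methylbuta-1,3-diene) | C=CC(C)=C | starting material
12 | 4-bromo-2-(3-methylbut-2-en-1-yl)phenol | CC(C)=CCc1cc(Br)ccc1O | intermediate
13 | 6-bromo-2,2-dimethylchromane | CC1(C)CCc2cc(Br)ccc2O1 | intermediate
14 | 1-[5,7-bis(methoxymethoxy)-2,2-dimethylchroman-6-yl]-3-(2,2-dimethylchroman-6-yl)propan-1-one | CC1(C)CCc2cc(CCC(=O)c3c(OCOC)cc4c(c3OCOC)CCC(C)(C)O4)ccc2O1 | intermediate
15 | 1-(5,7-dihydroxy-2,2-dimethylchroman-6-yl)-3-(2,2-dimethylchroman-6-yl)propan-1-one | CC1(C)CCc2cc(CCC(=O)c3c(O)cc4c(c3O)CCC(C)(C)O4)ccc2O1 | target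

**Step count**
Total steps: 5 (step 5 is a two-stage one-pot). Longest linear sequence: 4 (steps 1, 2, 3, 5).

**Three steps most likely to fail**

Step 5 (key coupling). The carbinol carbon of 9 carries a di-ortho-substituted aryl group, so alkoxide formation or reductive elimination may be slow. β-Hydride elimination to the aryl vinyl ketone or protonation to the ethyl ketone may then take over. Fallback: move the homoenolate arylation onto an unhindered ester homoenolate and attach ring A afterwards. It sets out from 13 and returns at 14. (1-Ethoxycyclopropoxy)trimethylsilane and ZnCl2 in Et2O give the zinc ester homoenolate bis(3-ethoxy-3-oxopropyl)zinc F1. Negishi coupling of this with 13 (Pd(OAc)2, SPhos, THF, 50 °C) gives ethyl 3-(2,2-dimethylchroman-6-yl)propanoate F2. This ester is added at −78 °C to aryllithium 7, made from 5 as in step 3; the di-ortho-substituted aryl ketone resists a second addition. The product is 14, which then goes through the methanolic HCl stage of step 5 to 15.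

Step 3 (metalation and capture). Some lithiation at C8, between OMOM and the ring oxygen, may occur, and the hindered aryllithium may be captured inefficiently by cyclopropanone. Fallback: build the three-membered ring on an ester instead of adding to cyclopropanone. It sets out from 5 and returns at 9. Compound 5 is lithiated as before and quenched with ClCO2Me to give methyl 5,7-bis(methoxymethoxy)-2,2-dimethylchromane-6-carboxylate F3. Any C8 isomer is removed at this stage by chromatography; in the wanted isomer the single aromatic proton shows an NOE to only one OCH2O group. A Kulinkovich cyclopropanation (EtMgBr, Ti(OiPr)4, THF, 0 °C → rt) then converts the ester into 9.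

Step 1 (mono-annulation of phloroglucinol). Double chroman formation and unreacted triol can lower the yield. Fallback: an acylative annulation whose product is deactivated towards a second reaction. It sets out from 1 and returns at 4. Compound 1 and 3-methylbut-2-enoic acid in MeSO3H/P2O5 at 70 °C (Friedel–Crafts acylation, then oxa-Michael closure) give 5,7-dihydroxy-2,2-dimethylchroman-4-one F4. Ionic hydrogenation of the electron-rich aryl ketone (Et3SiH, CF3CO2H, rt) removes the C4 carbonyl and gives 4.

**Further compounds**
F1 | step 5 | bis(3-ethoxy-3-oxopropyl)zinc | CCOC(=O)CC[Zn]CCC(=O)OCC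
F2 | step 5 | ethyl 3-(2,2-dimethylchroman-6-yl)propanoate | CCOC(=O)CCc1ccc2OC(C)(C)CCc2c1
F3 | step 3 | methyl 5,7-bis(methoxymethoxy)-2,2-dimethylchromane-6-carboxylate | COC(=O)c1c(OCOC)cc2OC(C)(C)CCc2c1OCOC
F4 | step 1 | 5,7-dihydroxy-2,2-dimethylchroman-4-one | CC1(C)CC(=O)c2c(O)cc(O)cc2O1
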